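The runs come from a simulation with constants of no real substance, and the scatter is random.

A closed, stirred vessel held at one temperature receives substrate and coupling partner, and we want the target standing in each flask at the set time.

| setting | north | south-east | ash | cedar | oak | larch |
|---|---|---|---|---|---|---|
| substrate | 0.020 M | 0.020 M | 0.020 M | 0.020 M | 0.020 M | 0.020 M |
| coupling partner | 0.0060 M | 0.0090 M | 0.0120 M | 0.0120 M | 0.0120 M | 0.0120 M |
| temperature | 70 °C | 112 °C | 150 °C | 125 °C | 75 °C | 100 °C |
| remark | run made earlier | run made earlier |  |  |  |  |
| time |  |  | 2.0 h | 2.0 h | 2.0 h | 2.0 h |

| run | time / h | target / % |
|---|---|---|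
| north | 8.00 | 0 |
| north | 10.0 | 0.4 |
| north | 20.0 | 0.6 |
| north | 40.0 | 1.9 |
| north | 48.0 | 2.0 |
| north | 72.0 | 5.0 |
| south-east | 1.50 | 1.0 |
| south-east | 3.00 | 6.1 |
| south-east | 4.00 | 11.2 |
| south-east | 6.00 | 18.4 |
| south-east | 8.00 | 18.2 |
| south-east | 10.0 | 15.3 |

(each reading ± 0.5 percentage points)
- percentages count the substrate that a species holds: one side product counts as two
- target is meant together with its idle adduct
- steps that have been proposed: substrate + coupling partner + released group -> target + 2 released group; substrate + coupling partner -> target + released group; substrate + target -> side product; coupling partner + target <-> idle adduct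
- the flask that comes out highest in amount of target, in percent of the substrate charged, or "all alike" when all lie within 1.5 percentage points (ash / cedar / oak / larch / all alike)
- target at the end, in percent of the substrate charged, ash
- target at the end, in percent of the substrate charged, cedar
- target at the end, in percent of the substrate charged, oak
- target at the end, in percent of the substrate charged, larch

Which flasks leave the lag in time? North took 72.0 h to show 5.0% and south-east 3.00 h to show 6.1%, so we read a speed-up of about 24.0 between 70 °C and 112 °C, a rough figure, for the two runs differ in partner charge as well. Oak and larch are colder than south-east and get less time than its 3.00 h, so we expect both to stay low.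

How high can the hot flasks go? Under the proposed steps, each partner turned over takes one substrate and gives one target, raising target minus substrate by two units. The side step takes one of each and leaves that difference unchanged. With less partner charged than substrate, target minus substrate stands, once the partner is turned over, at the balance line, twice the partner-to-substrate ratio less one: 20.0%. Each unit of partner still free or held as idle adduct lowers it by two.

Where does the set time fall against the peak? South-east's peak reading, 18.4% at 6.00 h, is 40.9% of what its partner allowed. Ash lies about as far above south-east as south-east lies above north, so we put its peak near 0.250 h, well before 2.0 h. Should ash by then hold next to no substrate, its target stands at or under the line. Cedar needs a speed-up of 3.00 to peak at 2.0 h, which seems plausible, and the same share of its partner gives 24.5%. So we name cedar.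

The forecast differs: 23% for ash, 18% for cedar, 0.2% for oak, 1.2% for larch, and ash highest, because “target settles slightly above 20%”.

The flasks give 13.9% for ash, 20.9% for cedar, 0.0970% for oak and 1.32% for larch, with cedar highest.

    substrate + coupling partner + released group → target + 2 released group (k = 47.0 M⁻² min⁻¹, Ea = 67.0 kJ mol⁻¹)
    substrate + coupling partner → target + released group (k = 0.00470 M⁻¹ min⁻¹, Ea = 90.0 kJ mol⁻¹)
    substrate + target → side product (k = 0.140 M⁻¹ min⁻¹, Ea = 95.0 kJ mol⁻¹)
    coupling partner + target ⇌ idle adduct, settled at all times (K = 170 M⁻¹, ΔH = −20.0 kJ mol⁻¹)
    (constants at 100 °C)

In cedar at 2.00 h, the half-life of substrate is 2.3 h by the autocatalytic step and 4.4 h by the side step. Ash ends with 6.13% substrate, 8.49% of its partner free and 1.04% idle adduct, so the line gives 13.9% target. The neighbour of cedar charged with 0.020 M partner has a line of 100%, and with 27.2% substrate, 24.0% free partner and 16.4% adduct it stands at 46.5% target.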